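**Plan**

- Numbering used throughout: C1 = CH(i-Pr), C2 = the ketone next to it, C3 = CH2, C4 = C(CO2Me), C5 = CH, C6 = dienone C=O, C7=C8(Me), C9, C10, C11=C12(Me), C13 = enone C=O, C14 = CH2.
- Enabling feature: the C2 and C13 ketones are 1,4-related across C1–C14, so C1 is α to C2 and β to C13. The C1–C2 bond therefore needs an acyl-anion equivalent for C2 added to a C13 enal, and nitromethane serves as that equivalent.
- Retrosynthetic cuts, in order: C6–C7 (opens the 14-membered ring), C12–C13, C2–C3, C1–C2.
- Forward: Michael addition (C1–C2); nitronate SN2′ on a Baylis–Hillman acetate (C2–C3) and Nef reaction; Nozaki–Hiyama–Kishi union with a C7–C12 iodoalkene (C12–C13); Nozaki–Hiyama–Kishi closure of the only ring at C6–C7; oxidation.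
- Stereochemistry: C1 comes from the aminocatalyst; C4=C5 (E) from the SN2′ elimination, C7=C8 (E) from carboalumination, C11=C12 (Z) from an α-iodo-ylide olefination. Once C1 is α to the C2 ketone, only acidic or buffered conditions are used.

Key step: step 1

Assumption: the facial sense of the aminocatalyst is taken from the usual shielding model, under which the (R)-configured diphenylprolinol silyl ether leads to the (R)-aldehyde 3; if the sense proved opposite, the (S)-catalyst would be used instead.

**Step 1**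
Reactants: 1 (E)-4-methylpent-2-enal; 2 nitromethane
Product: 3 (3R)-4-methyl-3-(nitromethyl)pentanal
Conditions: (R)-2-[diphenyl(trimethylsilyloxy)methyl]pyrrolidine (10 mol%), PhCO2H (20 mol%), 2 (3 equiv), MeOH, rt
Reagents that add atoms: none
Why: The secondary amine condenses with 1 to an (E)-configured, s-trans iminium ion whose β-carbon (the future C1) takes up the nitronate of 2, and protonation and hydrolysis of the resulting enamine release 3 and the catalyst; this is the known diarylprolinol silyl ether-catalysed Michael addition of nitroalkanes to enals. No ring is closed; the step forms only the C1–C2 bond. The C1 stereocentre is controlled by the catalyst, whose diphenyl(silyloxy)methyl arm covers one face of the iminium ion, so that the R-configured amine should deliver the nitronate to the face that gives the R aldehyde. The step needs 1,4- rather than 1,2-addition and single rather than double addition, which iminium activation, the acid co-catalyst and the excess of 2 should secure; the β-isopropyl group is expected only to slow the addition. The nitro carbon enters as a masked C2 carbonyl that is already distinct from the C13 aldehyde, and C1 is not yet α to a carbonyl and so cannot epimerise at this stage.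

**Step 2**
Reactants: 3 (3R)-4-methyl-3-(nitromethyl)pentanal
Product: 4 (3R)-1,1-dimethoxy-4-methyl-3-(nitromethyl)pentane
Conditions: HC(OMe)3, TsOH·H2O (cat.), MeOH, rt
Reagents that add atoms: trimethyl orthoformate, COC(OC)OC
Why: Acid-catalysed acetalisation with the orthoformate as water scavenger masks the C13 aldehyde before any base is used, leaves the nitro group free and cannot affect C1, which is not α to a carbonyl.

**Step 3**
Reactants: 5 methyl acrylate; 6 2,2-dimethoxyacetaldehyde
Product: 7 methyl 3-hydroxy-4,4-dimethoxy-2-methylidenebutanoate (racemic)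
Conditions: DABCO (1 equiv), 1,4-dioxane/H2O (1:1), rt
Reagents that add atoms: none
Why: In this Morita–Baylis–Hillman reaction the DABCO–acrylate zwitterion adds to the activated α,α-dialkoxy aldehyde, and the racemic carbinol centre is irrelevant because that carbon becomes the sp2 carbon C5.

**Step 4**
Reactants: 7 methyl 3-hydroxy-4,4-dimethoxy-2-methylidenebutanoate
Product: 8 methyl 3-(acetyloxy)-4,4-dimethoxy-2-methylidenebutanoate (racemic)
Conditions: Ac2O, pyridine, DMAP (cat.), CH2Cl2, 0 °C
Reagents that add atoms: acetic anhydride, CC(=O)OC(C)=O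
Why: O-Acylation of the secondary allylic alcohol installs the leaving group for the allylic substitution, and the low temperature should keep the acetate from migrating to the primary allylic position.

**Step 5**
Reactants: 4 (3R)-1,1-dimethoxy-4-methyl-3-(nitromethyl)pentane; 8 methyl 3-(acetyloxy)-4,4-dimethoxy-2-methylidenebutanoate
Product: 9 methyl (2E)-2-[(3R)-5,5-dimethoxy-2-nitro-3-(propan-2-yl)pentyl]-4,4-dimethoxybut-2-enoate (both epimers at the nitro carbon)
Conditions: K2CO3 (1.2 equiv), DMF, 0 °C to rt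
Reagents that add atoms: none
Why: The nitronate of 4 adds to the methylidene carbon of the acrylate and acetate is then expelled (conjugate addition–elimination, overall SN2′), the established C-alkylation of nitroalkanes by Baylis–Hillman acetates; this forms C2–C3 and the C4=C5 bond with C6 anti to the ester (E), and the new C2 centre is erased in the next step.

**Step 6**
Reactants: 9 methyl (2E)-2-[(3R)-5,5-dimethoxy-2-nitro-3-(propan-2-yl)pentyl]-4,4-dimethoxybut-2-enoate
Product: 11 methyl (2E)-2-[(3R)-5,5-dimethoxy-2-oxo-3-(propan-2-yl)pentyl]-4,4-dimethoxybut-2-enoate, via sodium nitronate 10 (not isolated)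
Conditions: NaOMe (1.05 equiv), MeOH, 0 °C; then aq. TiCl3 (4 equiv), NH4OAc buffer (pH 5–6), THF/H2O, 0 °C to rt
Reagents that add atoms: water, O
Why: The Nef reaction in its reductive TiCl3 form takes the preformed nitronate to the imine, which is hydrolysed in the buffered medium to the C2 ketone; at pH 5–6 both acetals, the enoate and the now enolisable C1 centre should be preserved.

**Step 7**
Reactants: 11 methyl (2E)-2-[(3R)-5,5-dimethoxy-2-oxo-3-(propan-2-yl)pentyl]-4,4-dimethoxybut-2-enoate
Product: 12 methyl (2E)-2-[(3R)-2,5-dioxo-3-(propan-2-yl)pentyl]-4,4-dimethoxybut-2-enoate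
Conditions: PPTS (0.1 equiv), acetone/H2O (10:1), rt, stopped when 11 is consumed
Reagents that add atoms: water, O
Why: Acetal hydrolysis under weak acid should be selective because the aliphatic C13 acetal ionises readily, whereas the C6 acetal would have to form an oxocarbenium ion conjugated to the electron-poor acrylate and should react far more slowly.

**Step 8**
Reactants: 13 4-pentyn-1-ol
Product: 15 (4E)-5-iodo-4-methylpent-4-en-1-ol, via alkenylalane 14 (not isolated)
Conditions: AlMe3 (3 equiv), Cp2ZrCl2 (0.25 equiv), CH2Cl2, 0 °C to rt; then I2, THF, −30 to 0 °C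
Reagents that add atoms: trimethylaluminium, C[Al](C)C; iodine, II
Why: The zirconium-catalysed carboalumination (Negishi) adds methyl and aluminium syn across the alkyne with aluminium at the terminus, and iodinolysis with retention gives the E-iodoalkene that fixes the C7=C8 geometry.

**Step 9**
Reactants: 15 (4E)-5-iodo-4-methylpent-4-en-1-ol
Product: 18 (4E)-4-methyl-5-(trimethylsilyl)pent-4-en-1-ol, via dilithio alkoxide 16 (not isolated), via bis-silyl ether 17 (not isolated)
Conditions: t-BuLi (3.1 equiv), Et2O, −78 °C; Me3SiCl (2.5 equiv), −78 °C to rt; then 1 M HCl, rt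
Reagents that add atoms: chlorotrimethylsilane, C[Si](C)(C)Cl
Why: Lithium–iodine exchange proceeds with retention of alkene geometry, both the alkenyllithium and the alkoxide are silylated, and only the labile O–Si bond is cleaved on acidic work-up, so C7 is stored as a vinylsilane that is inert to the first chromium-mediated coupling.

**Step 10**
Reactants: 18 (4E)-4-methyl-5-(trimethylsilyl)pent-4-en-1-ol
Product: 19 (4E)-4-methyl-5-(trimethylsilyl)pent-4-enal
Conditions: Dess–Martin periodinane, CH2Cl2, 0 °C to rt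
Reagents that add atoms: none
Why: Dess–Martin oxidation takes the primary alcohol to the aldehyde without touching the vinylsilane.

**Step 11**
Reactants: 19 (4E)-4-methyl-5-(trimethylsilyl)pent-4-enal
Product: 20 [(1E,5Z)-6-iodo-2-methylhepta-1,5-dien-1-yl]trimethylsilane
Conditions: EtPPh3I, n-BuLi, THF, 0 °C to rt; I2, −78 °C; NaN(SiMe3)2, −78 to −20 °C; then 19, −78 °C to rt
Reagents that add atoms: ethyltriphenylphosphonium iodide, CC[P+](c1ccccc1)(c1ccccc1)c1ccccc1.[I-]; iodine, II
Why: This Stork–Zhao-type Wittig olefination with the non-stabilised α-iodo ylide Ph3P=C(I)CH3 passes through the kinetically favoured cis-oxaphosphetane and should give the (Z)-2-iodoalkene, which fixes the C11=C12 geometry.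

**Step 12**
Reactants: 12 methyl (2E)-2-[(3R)-2,5-dioxo-3-(propan-2-yl)pentyl]-4,4-dimethoxybut-2-enoate; 20 [(1E,5Z)-6-iodo-2-methylhepta-1,5-dien-1-yl]trimethylsilane
Product: 21 methyl (2E)-2-[(3R,6Z,10E)-5-hydroxy-6,10-dimethyl-2-oxo-3-(propan-2-yl)-11-(trimethylsilyl)undeca-6,10-dien-1-yl]-4,4-dimethoxybut-2-enoate (both carbinol epimers)
Conditions: 20 (1.5 equiv), CrCl2 (4 equiv), NiCl2 (2 mol%), DMSO, rt
Reagents that add atoms: none
Why: In this Nozaki–Hiyama–Kishi coupling zerovalent nickel formed from NiCl2 inserts into the C–I bond, the alkenyl group passes to chromium with retention of the Z geometry and adds only to the aldehyde, not to the ketone, ester, acetal or vinylsilane; the C13 carbinol epimers are merged in the next step.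

**Step 13**
Reactants: 21 methyl (2E)-2-[(3R,6Z,10E)-5-hydroxy-6,10-dimethyl-2-oxo-3-(propan-2-yl)-11-(trimethylsilyl)undeca-6,10-dien-1-yl]-4,4-dimethoxybut-2-enoate
Product: 22 methyl (2E)-2-[(3R,6Z,10E)-6,10-dimethyl-2,5-dioxo-3-(propan-2-yl)-11-(trimethylsilyl)undeca-6,10-dien-1-yl]-4,4-dimethoxybut-2-enoate
Conditions: Dess–Martin periodinane, pyridine, CH2Cl2, 0 °C to rt
Reagents that add atoms: none
Why: Dess–Martin oxidation of the allylic alcohol under pyridine buffering gives the Z-enone and the 1,4-diketone pattern without a base strong enough to epimerise C1 or isomerise C11=C12.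

**Step 14**
Reactants: 22 methyl (2E)-2-[(3R,6Z,10E)-6,10-dimethyl-2,5-dioxo-3-(propan-2-yl)-11-(trimethylsilyl)undeca-6,10-dien-1-yl]-4,4-dimethoxybut-2-enoate
Product: 23 methyl (2E)-2-[(3R,6Z,10E)-11-iodo-6,10-dimethyl-2,5-dioxo-3-(propan-2-yl)undeca-6,10-dien-1-yl]-4,4-dimethoxybut-2-enoate
Conditions: N-iodosuccinimide (1.3 equiv), (CF3)2CHOH, 0 °C
Reagents that add atoms: N-iodosuccinimide, O=C1CCC(=O)N1I
Why: Iododesilylation is an ipso electrophilic substitution through a β-silyl cation and occurs with retention, and it should be chemoselective because the vinylsilane is the only electron-rich alkene left, the other two being conjugated to carbonyl groups.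

**Step 15**
Reactants: 23 methyl (2E)-2-[(3R,6Z,10E)-11-iodo-6,10-dimethyl-2,5-dioxo-3-(propan-2-yl)undeca-6,10-dien-1-yl]-4,4-dimethoxybut-2-enoate
Product: 24 methyl (2E)-2-[(3R,6Z,10E)-11-iodo-6,10-dimethyl-2,5-dioxo-3-(propan-2-yl)undeca-6,10-dien-1-yl]-4-oxobut-2-enoate
Conditions: TsOH·H2O (0.2 equiv), acetone/H2O (10:1), rt
Reagents that add atoms: water, O
Why: Hydrolysis of the remaining, deactivated acetal needs the stronger sulfonic acid, and the water-rich medium should disfavour dehydrative furan formation from the 1,4-diketone while leaving the iodoalkene untouched.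

**Step 16**
Reactants: 24 methyl (2E)-2-[(3R,6Z,10E)-11-iodo-6,10-dimethyl-2,5-dioxo-3-(propan-2-yl)undeca-6,10-dien-1-yl]-4-oxobut-2-enoate
Product: 25 methyl (1E,4E,8Z,12R)-3-hydroxy-5,9-dimethyl-10,13-dioxo-12-(propan-2-yl)cyclotetradeca-1,4,8-triene-1-carboxylate (both carbinol epimers)
Conditions: CrCl2 (10 equiv), NiCl2 (5 mol%), DMSO/THF (3:1), rt, syringe-pump addition of 24 to a final 2 mM
Reagents that add atoms: none
Why: The intramolecular Nozaki–Hiyama–Kishi reaction at high dilution joins C7 to the C6 aldehyde and closes the 14-membered ring with retention of the C7=C8 geometry, tolerating the two ketones and the ester; the two C6 carbinol epimers converge in the last step.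

**Step 17**
Reactants: 25 methyl (1E,4E,8Z,12R)-3-hydroxy-5,9-dimethyl-10,13-dioxo-12-(propan-2-yl)cyclotetradeca-1,4,8-triene-1-carboxylate
Product: 26 methyl sarcoate, methyl (1E,4E,8Z,12R)-5,9-dimethyl-3,10,13-trioxo-12-(propan-2-yl)cyclotetradeca-1,4,8-triene-1-carboxylate
Conditions: Dess–Martin periodinane, pyridine, CH2Cl2, 0 °C
Reagents that add atoms: none
Why: Dess–Martin oxidation of the doubly allylic alcohol gives the cross-conjugated C6 ketone under buffered, non-basic conditions that should leave the C1 centre and the three alkene geometries as set.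

**Compound list**

1 | (E)-4-methylpent-2-enal | CC(C)/C=C/C=O | starting material
2 | nitromethane | C[N+](=O)[O-] | starting material
3 | (3R)-4-methyl-3-(nitromethyl)pentanal | O=CC[C@H](C(C)C)C[N+](=O)[O-] | intermediate
4 | (3R)-1,1-dimethoxy-4-methyl-3-(nitromethyl)pentane | COC(OC)C[C@H](C(C)C)C[N+](=O)[O-] | intermediate
5 | methyl acrylate | C=CC(=O)OC | starting material
6 | 2,2-dimethoxyacetaldehyde | COC(OC)C=O | starting material
7 | methyl 3-hydroxy-4,4-dimethoxy-2-methylidenebutanoate (racemic) | COC(=O)C(=C)C(O)C(OC)OC | intermediate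
8 | methyl 3-(acetyloxy)-4,4-dimethoxy-2-methylidenebutanoate (racemic) | COC(=O)C(=C)C(OC(C)=O)C(OC)OC | intermediate
9 | methyl (2E)-2-[(3R)-5,5-dimethoxy-2-nitro-3-(propan-2-yl)pentyl]-4,4-dimethoxybut-2-enoate (both epimers at the nitro carbon) | COC(OC)C[C@H](C(C)C)C([N+](=O)[O-])C/C(C(=O)OC)=C\C(OC)OC | intermediate
10 | sodium nitronate of 9 (not isolated) | COC(OC)C[C@H](C(C)C)C(C/C(C(=O)OC)=C\C(OC)OC)=[N+]([O-])[O-].[Na+] | intermediate
11 | methyl (2E)-2-[(3R)-5,5-dimethoxy-2-oxo-3-(propan-2-yl)pentyl]-4,4-dimethoxybut-2-enoate | COC(OC)C[C@H](C(C)C)C(=O)C/C(C(=O)OC)=C\C(OC)OC | intermediate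
12 | methyl (2E)-2-[(3R)-2,5-dioxo-3-(propan-2-yl)pentyl]-4,4-dimethoxybut-2-enoate | O=CC[C@H](C(C)C)C(=O)C/C(C(=O)OC)=C\C(OC)OC | intermediate
13 | 4-pentyn-1-ol | C#CCCCO | starting material
14 | dimethylaluminium alkoxide of (4E)-5-(dimethylalumanyl)-4-methylpent-4-en-1-ol (not isolated) | C[Al](C)OCCC/C(C)=C/[Al](C)C | intermediate
15 | (4E)-5-iodo-4-methylpent-4-en-1-ol | OCCC/C(C)=C/I | intermediate
16 | lithium (4E)-5-lithio-4-methylpent-4-en-1-olate (not isolated) | [Li]OCCC/C(C)=C/[Li] | intermediate
17 | trimethyl{[(4E)-4-methyl-5-(trimethylsilyl)pent-4-en-1-yl]oxy}silane (not isolated) | C[Si](C)(C)OCCC/C(C)=C/[Si](C)(C)C | intermediate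
18 | (4E)-4-methyl-5-(trimethylsilyl)pent-4-en-1-ol | OCCC/C(C)=C/[Si](C)(C)C | intermediate
19 | (4E)-4-methyl-5-(trimethylsilyl)pent-4-enal | O=CCC/C(C)=C/[Si](C)(C)C | intermediate
20 | [(1E,5Z)-6-iodo-2-methylhepta-1,5-dien-1-yl]trimethylsilane | C/C(I)=C/CC/C(C)=C/[Si](C)(C)C | intermediate
21 | methyl (2E)-2-[(3R,6Z,10E)-5-hydroxy-6,10-dimethyl-2-oxo-3-(propan-2-yl)-11-(trimethylsilyl)undeca-6,10-dien-1-yl]-4,4-dimethoxybut-2-enoate (both carbinol epimers) | C[Si](C)(C)/C=C(\C)CC/C=C(/C)C(O)C[C@H](C(C)C)C(=O)C/C(C(=O)OC)=C\C(OC)OC | intermediate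
22 | methyl (2E)-2-[(3R,6Z,10E)-6,10-dimethyl-2,5-dioxo-3-(propan-2-yl)-11-(trimethylsilyl)undeca-6,10-dien-1-yl]-4,4-dimethoxybut-2-enoate | C[Si](C)(C)/C=C(\C)CC/C=C(/C)C(=O)C[C@H](C(C)C)C(=O)C/C(C(=O)OC)=C\C(OC)OC | intermediate
23 | methyl (2E)-2-[(3R,6Z,10E)-11-iodo-6,10-dimethyl-2,5-dioxo-3-(propan-2-yl)undeca-6,10-dien-1-yl]-4,4-dimethoxybut-2-enoate | I/C=C(\C)CC/C=C(/C)C(=O)C[C@H](C(C)C)C(=O)C/C(C(=O)OC)=C\C(OC)OC | intermediate
24 | methyl (2E)-2-[(3R,6Z,10E)-11-iodo-6,10-dimethyl-2,5-dioxo-3-(propan-2-yl)undeca-6,10-dien-1-yl]-4-oxobut-2-enoate | I/C=C(\C)CC/C=C(/C)C(=O)C[C@H](C(C)C)C(=O)C/C(C(=O)OC)=C\C=O | intermediate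
25 | methyl (1E,4E,8Z,12R)-3-hydroxy-5,9-dimethyl-10,13-dioxo-12-(propan-2-yl)cyclotetradeca-1,4,8-triene-1-carboxylate (both carbinol epimers) | COC(=O)/C1=C/C(O)/C=C(\C)CC/C=C(/C)C(=O)C[C@H](C(C)C)C(=O)C1 | intermediate
26 | methyl sarcoate, methyl (1E,4E,8Z,12R)-5,9-dimethyl-3,10,13-trioxo-12-(propan-2-yl)cyclotetradeca-1,4,8-triene-1-carboxylate | COC(=O)/C1=C/C(=O)/C=C(\C)CC/C=C(/C)C(=O)C[C@H](C(C)C)C(=O)C1 | target

**Step count and risks**

Total steps: 17. Longest linear sequence: 11 steps (1, 2, 5, 6, 7, 12, 13, 14, 15, 16, 17; the branch through steps 3 and 4 is equally long).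

Step 16, ring closure. Intermolecular coupling may outrun cyclisation even at high dilution, and divalent chromium may transfer an electron to the doubly activated C4=C5 alkene of the aldehyde. The fallback closes the ring by olefin metathesis at C7=C8; it sets out from 12 and returns at 25. Aldehyde 12 would be coupled (CrCl2, NiCl2, DMSO) with (5Z)-6-iodo-2-methylhepta-1,5-diene F1, itself made from commercial 4-methylpent-4-enal by the α-iodo-ylide olefination of step 11, to give the isopropenyl-terminated C13 carbinol F2. Dess–Martin oxidation would give the corresponding enone F3, and TsOH in wet acetone would release the C6 aldehyde F4. A second CrCl2/NiCl2 coupling, now with iodoethene, would give the divinyl carbinol F5. Ring-closing metathesis between the vinyl and isopropenyl groups of F5 (second-generation Grubbs catalyst, toluene, 80 °C, high dilution) should then give 25, which rejoins the route at step 17; the C7=C8 geometry would here rest on the preference of the ring and would need to be checked.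

Step 7, differentiation of the two acetals. Hydrolysis of the C6 acetal may keep pace with that of the C13 acetal, so that the two aldehyde carbons lose their differentiation. The fallback replaces the rate difference by an orthogonal S,S-acetal at C13; it sets out from 3 and returns at 12. Aldehyde 3 would be converted with propane-1,3-dithiol and BF3·OEt2 into 2-[(2R)-3-methyl-2-(nitromethyl)butyl]-1,3-dithiane F6. The SN2′ reaction with 8 under the conditions of step 5 would give the dithianyl nitro ester F7, and the TiCl3 Nef reaction of step 6 the dithianyl ketone F8. Removal of the dithiane under alkylative conditions (MeI, CaCO3, MeCN/H2O, 40 °C), to which the O,O-acetal at C6 is inert, should give 12.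

Step 5, nitronate SN2′. Nitrous acid may be lost from the product under the basic conditions, the product nitronate may be alkylated a second time, or the C4=C5 geometry may erode in the elimination. The fallback forms C2–C3 by conjugate addition and C4=C5 by a separate olefination; it sets out from 4 and returns at 11. Nitroalkane 4 would be added (catalytic DBU, MeCN) to methyl 2-(dimethoxyphosphoryl)acrylate to give the γ-nitro phosphonate, methyl (5R)-2-(dimethoxyphosphoryl)-7,7-dimethoxy-4-nitro-5-(propan-2-yl)heptanoate F9. The TiCl3 Nef reaction of step 6 would give the keto phosphonate, methyl (5R)-2-(dimethoxyphosphoryl)-7,7-dimethoxy-4-oxo-5-(propan-2-yl)heptanoate F10. Horner–Wadsworth–Emmons olefination of F10 with 6 under mild conditions (LiCl, i-Pr2NEt, MeCN) should give the E-enoate 11.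

**Further compounds**

F1 | step 16 | (5Z)-6-iodo-2-methylhepta-1,5-diene | C/C(I)=C/CCC(C)=C
F2 | step 16 | methyl (2E)-2-[(3R,6Z)-5-hydroxy-6,10-dimethyl-2-oxo-3-(propan-2-yl)undeca-6,10-dien-1-yl]-4,4-dimethoxybut-2-enoate | C=C(C)CC/C=C(/C)C(O)C[C@H](C(C)C)C(=O)C/C(C(=O)OC)=C\C(OC)OC
F3 | step 16 | methyl (2E)-2-[(3R,6Z)-6,10-dimethyl-2,5-dioxo-3-(propan-2-yl)undeca-6,10-dien-1-yl]-4,4-dimethoxybut-2-enoate | C=C(C)CC/C=C(/C)C(=O)C[C@H](C(C)C)C(=O)C/C(C(=O)OC)=C\C(OC)OC
F4 | step 16 | methyl (2E)-2-[(3R,6Z)-6,10-dimethyl-2,5-dioxo-3-(propan-2-yl)undeca-6,10-dien-1-yl]-4-oxobut-2-enoate | C=C(C)CC/C=C(/C)C(=O)C[C@H](C(C)C)C(=O)C/C(C(=O)OC)=C\C=O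
F5 | step 16 | methyl (2E)-2-[(3R,6Z)-6,10-dimethyl-2,5-dioxo-3-(propan-2-yl)undeca-6,10-dien-1-yl]-4-hydroxyhexa-2,5-dienoate | C=C(C)CC/C=C(/C)C(=O)C[C@H](C(C)C)C(=O)C/C(C(=O)OC)=C\C(O)C=C
F6 | step 7 | 2-[(2R)-3-methyl-2-(nitromethyl)butyl]-1,3-dithiane | C1CSC(SC1)C[C@H](C(C)C)C[N+](=O)[O-]
F7 | step 7 | methyl (2E)-2-[(3R)-4-(1,3-dithian-2-yl)-2-nitro-3-(propan-2-yl)butyl]-4,4-dimethoxybut-2-enoate | C1CSC(SC1)C[C@H](C(C)C)C([N+](=O)[O-])C/C(C(=O)OC)=C\C(OC)OC
F8 | step 7 | methyl (2E)-2-[(3R)-4-(1,3-dithian-2-yl)-2-oxo-3-(propan-2-yl)butyl]-4,4-dimethoxybut-2-enoate | C1CSC(SC1)C[C@H](C(C)C)C(=O)C/C(C(=O)OC)=C\C(OC)OC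
F9 | step 5 | methyl (5R)-2-(dimethoxyphosphoryl)-7,7-dimethoxy-4-nitro-5-(propan-2-yl)heptanoate | COC(OC)C[C@H](C(C)C)C([N+](=O)[O-])CC(C(=O)OC)P(=O)(OC)OC
F10 | step 5 | methyl (5R)-2-(dimethoxyphosphoryl)-7,7-dimethoxy-4-oxo-5-(propan-2-yl)heptanoate | COC(OC)C[C@H](C(C)C)C(=O)CC(C(=O)OC)P(=O)(OC)OC
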